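**Retrosynthetic overview** (C7/C8 = the former stilbene carbons of resveratrol units a, b, c; C7 carries the 4-oxyphenyl group)
1. Target 33 ⇐ octamethyl ether 32 (BBr3). The eight-membered ring is closed last, by Friedel–Crafts attack of the 3,5-dimethoxyphenyl ring on C3 of the dihydrobenzofuran onto a 4-methoxybenzylic cation at C7b (31 → 32).
2. The indane is made in one operation from cyano ester 15 and 3,5-dimethoxybenzyne: the carbanion carbon C8b bonds to one aryne carbon, and the aryl anion formed at the other closes 5-exo onto the ketone carbon C7c.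
3. Enabling feature: in the dioxygenated benzo ring of the indane the two ring-fusion carbons are neighbours. The one bonded to C8b is meta to both ring oxygens and the one bonded to C7c is ortho to an oxygen, which is the polarity of a 3-alkoxyaryne (nucleophile remote from O, electrophile next to O). C8b and C7c are 1,3-related through C8c, so a carbanion and a ketone on a three-carbon chain span the aryne.
4. 15 ⇐ rhodium-catalysed asymmetric conjugate addition of boronic acid 11 to alkylidene cyanoacetate 14 (sets C8c). 11 ⇐ enantioselective rhodium-carbene C–H insertion (sets C3 of the dihydrobenzofuran), then acid epimerization to trans.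
5. Ring order: dihydrobenzofuran (step 5), cyclopentane of the indane (step 13), eight-membered ring (step 18). C8b, C7c and C7b are set after the key step (steps 14, 15, 18).

Key step: step 13

Remark: the aryne precursor 22 is treated as not purchasable and is made in steps 10–12. The sense of induction of the chiral catalyst in step 5 is to be established on the first run. In step 9 it is assumed; the enantiomeric catalyst would be used if the first run shows the opposite sense.
Abbreviation used in names: DHB-4-yl = (2R,3R)-3-(3,5-dimethoxyphenyl)-6-methoxy-2-(4-methoxyphenyl)-2,3-dihydro-1-benzofuran-4-yl.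

Step 1
Reactants: 1 1-bromo-3,5-dimethoxybenzene; 2 3,5-dimethoxybenzoyl chloride
Product: 3 (2-bromo-4,6-dimethoxyphenyl)(3,5-dimethoxyphenyl)methanone
Conditions: AlCl3 (1.2 equiv), CH2Cl2, 0 → 23 °C
Reagents that add atoms: none
Why: Friedel–Crafts acylation should occur para to one methoxy group and ortho to the other (next to bromine), the usual site for 5-substituted 1,3-dimethoxybenzenes, because the carbon between the two methoxy groups is more hindered.

Step 2
Reactants: 3 (2-bromo-4,6-dimethoxyphenyl)(3,5-dimethoxyphenyl)methanone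
Product: 4 (2-bromo-6-hydroxy-4-methoxyphenyl)(3,5-dimethoxyphenyl)methanone
Conditions: BCl3 (1.1 equiv), CH2Cl2, −78 → 0 °C; H2O
Reagents that add atoms: none
Why: Chelation of BCl3 between the carbonyl oxygen and the ortho methoxy group should make the Lewis acid ether cleavage selective for that one ether.

Step 3
Reactants: 4 (2-bromo-6-hydroxy-4-methoxyphenyl)(3,5-dimethoxyphenyl)methanone; 5 4-methoxybenzyl chloride
Product: 6 {2-bromo-4-methoxy-6-[(4-methoxyphenyl)methoxy]phenyl}(3,5-dimethoxyphenyl)methanone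
Conditions: K2CO3, Bu4NI (cat.), DMF, 60 °C
Reagents that add atoms: none
Why: Williamson etherification installs the OCH2 carbon that becomes C2 of the dihydrobenzofuran, together with its 4-methoxyphenyl group.

Step 4
Reactants: 6 {2-bromo-4-methoxy-6-[(4-methoxyphenyl)methoxy]phenyl}(3,5-dimethoxyphenyl)methanone
Product: 7 hydrazone of 6 (E/Z mixture)
Conditions: N2H4·H2O (10 equiv), AcOH (cat.), n-BuOH, 100 °C, sealed tube
Reagents that add atoms: hydrazine (as hydrate), NN
Why: Acid-catalysed condensation of hydrazine with the diaryl ketone, run under forcing conditions because both ortho positions are substituted, gives the free hydrazone needed as diazo precursor.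

Step 5
Reactants: 7 hydrazone of 6
Product: 9 (2S,3R)-4-bromo-3-(3,5-dimethoxyphenyl)-6-methoxy-2-(4-methoxyphenyl)-2,3-dihydro-1-benzofuran (cis), via diaryldiazomethane 8 (not isolated)
Conditions: MnO2, CH2Cl2, 0 °C; filter; then Rh2(PTAD)4 (1 mol %; whichever enantiomer leads to the 2S,3R product), CH2Cl2, 0 → 23 °C
Reagents that add atoms: none
Why: MnO2 dehydrogenates the hydrazone to the diazo compound, whose donor/donor rhodium carbene inserts into the benzylic ether C–H bond five atoms away (intramolecular carbene C–H insertion); the chiral carboxylate ligands set C3 and the concerted insertion gives the cis-2,3-diaryl ring.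

Step 6
Reactants: 9 cis-dihydrobenzofuran bromide
Product: 10 (2R,3R)-4-bromo-3-(3,5-dimethoxyphenyl)-6-methoxy-2-(4-methoxyphenyl)-2,3-dihydro-1-benzofuran (trans)
Conditions: BF3·OEt2 (1 equiv), CH2Cl2, 0 → 23 °C
Reagents that add atoms: none
Why: The Lewis acid opens the C2–O bond reversibly to a 4-methoxybenzylic cation that recloses to the more stable trans isomer, so only C2 is inverted and the catalyst-set C3 is kept (acid-mediated epimerization).

Step 7
Reactants: 10 trans-dihydrobenzofuran bromide
Product: 11 (DHB-4-yl)boronic acid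
Conditions: n-BuLi, THF, −78 °C; B(OiPr)3; then 1 M HCl
Reagents that add atoms: triisopropyl borate, CC(C)OB(OC(C)C)OC(C)C; water, O
Why: Bromine–lithium exchange, borylation and hydrolysis is standard and tolerates the aryl ethers; boron sits meta to both ring oxygens, so protodeboronation should be slow.

Step 8
Reactants: 12 prop-2-en-1-yl cyanoacetate; 13 4-methoxyphenylglyoxal hydrate
Product: 14 prop-2-en-1-yl (2E)-2-cyano-4-(4-methoxyphenyl)-4-oxobut-2-enoate
Conditions: piperidinium acetate (5 mol %), 4 Å molecular sieves, CH2Cl2, 0 → 23 °C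
Reagents that add atoms: none
Why: Knoevenagel condensation at the aldehyde-level carbon of the glyoxal should give the E-alkylidene cyanoacetate with the aroyl group trans to the ester.

Step 9
Reactants: 11 (DHB-4-yl)boronic acid; 14 alkylidene cyanoacetate
Product: 15 prop-2-en-1-yl (3R)-2-cyano-3-(DHB-4-yl)-4-(4-methoxyphenyl)-4-oxobutanoate (both C2 epimers)
Conditions: [RhCl(C2H4)2]2 (2.5 mol %), (1R,4R)-2,5-diphenylbicyclo[2.2.2]octa-2,5-diene (5.5 mol %), KOH (10 mol %), 1,4-dioxane/H2O 10:1, 20 °C; aq. NH4Cl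
Reagents that add atoms: none
Why: Rhodium/chiral-diene-catalysed asymmetric 1,4-addition of an arylboronic acid to an alkylidene cyanoacetate delivers the aryl group to the carbon beta to nitrile and ester; the diene sets the new benzylic centre under catalyst control, and that centre is shielded from epimerization because the product rests as its cyanoacetate anion.

Step 10
Reactants: 16 3,5-dimethoxyphenol
Product: 17 3,5-dimethoxyphenyl N-(propan-2-yl)carbamate
Conditions: i-PrNCO, Et3N (cat.), CH2Cl2, 23 °C
Reagents that add atoms: isopropyl isocyanate, CC(C)N=C=O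
Why: Amine-catalysed addition of the phenol to the isocyanate gives a carbamate that directs ortho metalation and is easy to cleave later.

Step 11
Reactants: 17 3,5-dimethoxyphenyl N-(propan-2-yl)carbamate
Product: 20 3,5-dimethoxy-2-(trimethylsilyl)phenyl N-(propan-2-yl)carbamate, via N-silyl carbamate 18 (not isolated), via N-silyl C-silyl carbamate 19 (not isolated)
Conditions: TBSOTf, TMEDA, Et2O, 0 → 23 °C; n-BuLi (2 equiv), TMEDA, −78 °C; Me3SiCl; aq. NaHSO4
Reagents that add atoms: chlorotrimethylsilane, C[Si](C)(C)Cl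
Why: After transient N-silylation the carbamate and the neighbouring methoxy group together direct lithiation to the carbon between them (directed ortho metalation); the aryllithium is silylated and the N-silyl group is lost on work-up.

Step 12
Reactants: 20 3,5-dimethoxy-2-(trimethylsilyl)phenyl N-(propan-2-yl)carbamate
Product: 22 3,5-dimethoxy-2-(trimethylsilyl)phenyl trifluoromethanesulfonate, via silyl phenol 21 (not isolated)
Conditions: DBU, Et2NH, MeCN, 40 °C; then PhNTf2, 23 °C
Reagents that add atoms: N-phenylbis(trifluoromethanesulfonimide), O=S(=O)(N(c1ccccc1)S(=O)(=O)C(F)(F)F)C(F)(F)F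
Why: DBU-induced loss of isopropyl isocyanate (trapped by diethylamine) frees the phenoxide, which is triflated in the same flask (one-pot carbamate cleavage and O-sulfonylation).

Step 13
Reactants: 15 cyano ester; 22 silylaryl triflate
Product: 24 prop-2-en-1-yl (2S)-1-cyano-2-(DHB-4-yl)-3-hydroxy-4,6-dimethoxy-3-(4-methoxyphenyl)-2,3-dihydro-1H-indene-1-carboxylate (epimers at C1 and C3), via 3,5-dimethoxybenzyne 23 (not isolated)
Conditions: CsF (3 equiv), 22 (1.3 equiv, slow addition), MeCN, 23 → 50 °C; aq. NH4Cl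
Reagents that add atoms: none
Why: Proposed new method: fluoride turns 22 into 3,5-dimethoxybenzyne and deprotonates the cyanoacetate carbon of 15; the carbanion adds to the aryne carbon remote from the flanking methoxy group (the more distorted, more electrophilic terminus of a 3-alkoxyaryne), so the aryl anion forms ortho to that methoxy group and adds 5-exo-trig to the aroyl ketone three atoms away, a formal (3+2) annulation that closes the cyclopentane of the indane. The closest known reaction types are the acyl-alkylation of arynes with β-keto esters (carbanion addition, then attack of the aryl anion on a carbonyl) and aryne annulations in which the aryl anion closes a five- or six-membered ring onto an ester or ketone. The quaternary centre C1 and the carbinol centre C3 form as mixtures and need no control, because C1 becomes epimerizable in step 14 and C3 is replaced in step 15. The step needs C-arylation rather than O- or N-arylation, 5-exo attack on the ketone rather than 4-exo attack on the ester or nitrile or protonation by solvent, and retention at the benzylic C2. The ketone is favoured because it is the more electrophilic carbonyl and is reached through the less strained ring; C2 is protected because the adjacent cyanoacetate anion suppresses a second deprotonation and C2 is no longer alpha to a carbonyl once the ring has closed.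

Step 14
Reactants: 24 indanol cyano ester
Product: 27 (1S,2R)-2-(DHB-4-yl)-3-hydroxy-4,6-dimethoxy-3-(4-methoxyphenyl)-2,3-dihydro-1H-indene-1-carbonitrile (trans; both C3 epimers), via cyano acid 25 (not isolated), via cis nitrile 26 (not isolated)
Conditions: Pd(PPh3)4 (5 mol %), morpholine (3 equiv), THF, 23 → 50 °C; then DBU (1 equiv), 50 °C
Reagents that add atoms: none
Why: Palladium-catalysed deallylation gives the α-cyano acid, which decarboxylates to the nitrile as a C1 epimer mixture; DBU then equilibrates the acidic benzylic α-nitrile centre to the isomer with the nitrile trans to the bulky C2 aryl group (thermodynamic control).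

Step 15
Reactants: 27 trans hydroxy nitrile
Product: 28 (1S,2R,3R)-2-(DHB-4-yl)-4,6-dimethoxy-3-(4-methoxyphenyl)-2,3-dihydro-1H-indene-1-carbonitrile
Conditions: Et3SiH (10 equiv), CF3CO2H (3 equiv), CH2Cl2, −78 → −40 °C
Reagents that add atoms: none
Why: Ionic hydrogenation: the doubly benzylic tertiary carbinol ionizes at low temperature and the planar cation should take hydride on the face opposite the adjacent C2 aryl group, which gives the cis-2,3-diaryl relationship of the target (kinetic, sterically controlled delivery); the low temperature is chosen to outrun loss of H-2 and opening of the dihydrobenzofuran.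

Step 16
Reactants: 28 indane nitrile
Product: 29 (1S,2R,3R)-2-(DHB-4-yl)-4,6-dimethoxy-3-(4-methoxyphenyl)-2,3-dihydro-1H-indene-1-carbaldehyde
Conditions: i-Bu2AlH (1.5 equiv), toluene/CH2Cl2, −78 °C; aq. Rochelle salt, then dilute HCl
Reagents that add atoms: water, O
Why: Hydride reduction of the nitrile stops at the N-aluminio aldimine, which is hydrolysed to the aldehyde on work-up; C1 stays in the favoured trans arrangement.

Step 17
Reactants: 29 indane aldehyde; 30 4-methoxyphenylmagnesium bromide
Product: 31 [(1S,2R,3R)-2-(DHB-4-yl)-4,6-dimethoxy-3-(4-methoxyphenyl)-2,3-dihydro-1H-inden-1-yl](4-methoxyphenyl)methanol (both carbinol epimers)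
Conditions: THF, −78 → 0 °C; aq. NH4Cl
Reagents that add atoms: none
Why: Grignard addition to the aldehyde; the carbinol configuration does not matter because this centre is ionized in step 18.

Step 18
Reactants: 31 diaryl carbinol
Product: 32 octa-O-methyl derivative of the target
Conditions: BF3·OEt2 (2 equiv), CH2Cl2 (2 mM), −40 → 0 °C
Reagents that add atoms: none
Why: Ionization gives a 4-methoxybenzylic cation that should alkylate the 3,5-dimethoxyphenyl ring ortho to one methoxy group and para to the other (intramolecular Friedel–Crafts alkylation, eight-membered ring). The competing five-membered closure onto the benzofuran ring would need a trans-fused bicyclo[3.3.0]octane and is blocked by the trans arrangement at C1/C2. The new centre C7b is expected to form under reversible conditions in the configuration with the 4-methoxyphenyl group on the outside of the ring.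

Step 19
Reactants: 32 octa-O-methyl derivative of the target
Product: 33 target
Conditions: BBr3 (24 equiv), CH2Cl2, −78 → 0 °C; MeOH, then H2O
Reagents that add atoms: none
Why: Lewis acid cleavage of all eight aryl methyl ethers at low temperature; if the dihydrobenzofuran opens it should reclose to the same, more stable trans isomer.

**Compound list**
1 | 1-bromo-3,5-dimethoxybenzene | COc1cc(Br)cc(OC)c1 | starting material
2 | 3,5-dimethoxybenzoyl chloride | COc1cc(cc(OC)c1)C(Cl)=O | starting material
3 | (2-bromo-4,6-dimethoxyphenyl)(3,5-dimethoxyphenyl)methanone | COc1cc(OC)cc(c1)C(=O)c1c(Br)cc(OC)cc1OC | intermediate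
4 | (2-bromo-6-hydroxy-4-methoxyphenyl)(3,5-dimethoxyphenyl)methanone | COc1cc(OC)cc(c1)C(=O)c1c(Br)cc(OC)cc1O | intermediate
5 | 4-methoxybenzyl chloride | COc1ccc(CCl)cc1 | starting material
6 | {2-bromo-4-methoxy-6-[(4-methoxyphenyl)methoxy]phenyl}(3,5-dimethoxyphenyl)methanone | COc1ccc(COc2cc(OC)cc(Br)c2C(=O)c2cc(OC)cc(OC)c2)cc1 | intermediate
7 | hydrazone of 6 (E/Z mixture) | COc1ccc(COc2cc(OC)cc(Br)c2C(=NN)c2cc(OC)cc(OC)c2)cc1 | intermediate
8 | 1-bromo-2-[diazo(3,5-dimethoxyphenyl)methyl]-5-methoxy-3-[(4-methoxyphenyl)methoxy]benzene | COc1ccc(COc2cc(OC)cc(Br)c2C(=[N+]=[N-])c2cc(OC)cc(OC)c2)cc1 | intermediate (not isolated)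
9 | (2S,3R)-4-bromo-3-(3,5-dimethoxyphenyl)-6-methoxy-2-(4-methoxyphenyl)-2,3-dihydro-1-benzofuran (cis) | COc1ccc(cc1)[C@H]2Oc3cc(OC)cc(Br)c3[C@H]2c4cc(OC)cc(OC)c4 | intermediate
10 | (2R,3R)-4-bromo-3-(3,5-dimethoxyphenyl)-6-methoxy-2-(4-methoxyphenyl)-2,3-dihydro-1-benzofuran (trans) | COc1ccc(cc1)[C@@H]2Oc3cc(OC)cc(Br)c3[C@H]2c4cc(OC)cc(OC)c4 | intermediate
11 | (DHB-4-yl)boronic acid | COc1ccc(cc1)[C@@H]2Oc3cc(OC)cc(B(O)O)c3[C@H]2c4cc(OC)cc(OC)c4 | intermediate
12 | prop-2-en-1-yl cyanoacetate | C=CCOC(=O)CC#N | starting material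
13 | 4-methoxyphenylglyoxal hydrate | COc1ccc(cc1)C(=O)C(O)O | starting material
14 | prop-2-en-1-yl (2E)-2-cyano-4-(4-methoxyphenyl)-4-oxobut-2-enoate | C=CCOC(=O)/C(C#N)=C/C(=O)c1ccc(OC)cc1 | intermediate
15 | prop-2-en-1-yl (3R)-2-cyano-3-(DHB-4-yl)-4-(4-methoxyphenyl)-4-oxobutanoate (both C2 epimers) | C=CCOC(=O)C(C#N)[C@@H](C(=O)c1ccc(OC)cc1)c1cc(OC)cc2O[C@@H](c3ccc(OC)cc3)[C@H](c3cc(OC)cc(OC)c3)c12 | intermediate
16 | 3,5-dimethoxyphenol | COc1cc(O)cc(OC)c1 | starting material
17 | 3,5-dimethoxyphenyl N-(propan-2-yl)carbamate | COc1cc(OC)cc(OC(=O)NC(C)C)c1 | intermediate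
18 | 3,5-dimethoxyphenyl N-[tert-butyl(dimethyl)silyl]-N-(propan-2-yl)carbamate | COc1cc(OC)cc(OC(=O)N(C(C)C)[Si](C)(C)C(C)(C)C)c1 | intermediate (not isolated)
19 | 3,5-dimethoxy-2-(trimethylsilyl)phenyl N-[tert-butyl(dimethyl)silyl]-N-(propan-2-yl)carbamate | COc1cc(OC)c([Si](C)(C)C)c(OC(=O)N(C(C)C)[Si](C)(C)C(C)(C)C)c1 | intermediate (not isolated)
20 | 3,5-dimethoxy-2-(trimethylsilyl)phenyl N-(propan-2-yl)carbamate | COc1cc(OC)c([Si](C)(C)C)c(OC(=O)NC(C)C)c1 | intermediate
21 | 3,5-dimethoxy-2-(trimethylsilyl)phenol | COc1cc(OC)c([Si](C)(C)C)c(O)c1 | intermediate (not isolated)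
22 | 3,5-dimethoxy-2-(trimethylsilyl)phenyl trifluoromethanesulfonate | COc1cc(OC)c([Si](C)(C)C)c(OS(=O)(=O)C(F)(F)F)c1 | intermediate
23 | 3,5-dimethoxybenzyne (1,2-didehydro-3,5-dimethoxybenzene) | COC1=CC(OC)=CC#C1 | intermediate (not isolated)
24 | prop-2-en-1-yl (2S)-1-cyano-2-(DHB-4-yl)-3-hydroxy-4,6-dimethoxy-3-(4-methoxyphenyl)-2,3-dihydro-1H-indene-1-carboxylate (epimers at C1 and C3) | C=CCOC(=O)C1(C#N)c2cc(OC)cc(OC)c2C(O)(c2ccc(OC)cc2)[C@H]1c1cc(OC)cc2O[C@@H](c3ccc(OC)cc3)[C@H](c3cc(OC)cc(OC)c3)c12 | intermediate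
25 | (2S)-1-cyano-2-(DHB-4-yl)-3-hydroxy-4,6-dimethoxy-3-(4-methoxyphenyl)-2,3-dihydro-1H-indene-1-carboxylic acid (epimers at C1 and C3) | OC(=O)C1(C#N)c2cc(OC)cc(OC)c2C(O)(c2ccc(OC)cc2)[C@H]1c1cc(OC)cc2O[C@@H](c3ccc(OC)cc3)[C@H](c3cc(OC)cc(OC)c3)c12 | intermediate (not isolated)
26 | (1R,2R)-2-(DHB-4-yl)-3-hydroxy-4,6-dimethoxy-3-(4-methoxyphenyl)-2,3-dihydro-1H-indene-1-carbonitrile (cis; both C3 epimers) | N#C[C@H]1c2cc(OC)cc(OC)c2C(O)(c2ccc(OC)cc2)[C@H]1c1cc(OC)cc2O[C@@H](c3ccc(OC)cc3)[C@H](c3cc(OC)cc(OC)c3)c12 | intermediate (not isolated)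
27 | (1S,2R)-2-(DHB-4-yl)-3-hydroxy-4,6-dimethoxy-3-(4-methoxyphenyl)-2,3-dihydro-1H-indene-1-carbonitrile (trans; both C3 epimers) | N#C[C@@H]1c2cc(OC)cc(OC)c2C(O)(c2ccc(OC)cc2)[C@H]1c1cc(OC)cc2O[C@@H](c3ccc(OC)cc3)[C@H](c3cc(OC)cc(OC)c3)c12 | intermediate
28 | (1S,2R,3R)-2-(DHB-4-yl)-4,6-dimethoxy-3-(4-methoxyphenyl)-2,3-dihydro-1H-indene-1-carbonitrile | N#C[C@@H]1c2cc(OC)cc(OC)c2[C@@H](c2ccc(OC)cc2)[C@H]1c1cc(OC)cc2O[C@@H](c3ccc(OC)cc3)[C@H](c3cc(OC)cc(OC)c3)c12 | intermediate
29 | (1S,2R,3R)-2-(DHB-4-yl)-4,6-dimethoxy-3-(4-methoxyphenyl)-2,3-dihydro-1H-indene-1-carbaldehyde | O=C[C@@H]1c2cc(OC)cc(OC)c2[C@@H](c2ccc(OC)cc2)[C@H]1c1cc(OC)cc2O[C@@H](c3ccc(OC)cc3)[C@H](c3cc(OC)cc(OC)c3)c12 | intermediate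
30 | 4-methoxyphenylmagnesium bromide | COc1ccc([Mg]Br)cc1 | starting material
31 | [(1S,2R,3R)-2-(DHB-4-yl)-4,6-dimethoxy-3-(4-methoxyphenyl)-2,3-dihydro-1H-inden-1-yl](4-methoxyphenyl)methanol (both carbinol epimers) | OC(c1ccc(OC)cc1)[C@@H]1c2cc(OC)cc(OC)c2[C@@H](c2ccc(OC)cc2)[C@H]1c1cc(OC)cc2O[C@@H](c3ccc(OC)cc3)[C@H](c3cc(OC)cc(OC)c3)c12 | intermediate
32 | octa-O-methyl derivative of the target (all six stereocentres as in the target) | COc1ccc([C@@H]2c3c(OC)cc(OC)cc3[C@H]3[C@H](c4ccc(OC)cc4)c4c(OC)cc(OC)cc4[C@@H]4c5c(cc(OC)cc5[C@H]23)O[C@H]4c2ccc(OC)cc2)cc1 | intermediate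
33 | target | Oc1ccc([C@@H]2c3c(O)cc(O)cc3[C@H]3[C@H](c4ccc(O)cc4)c4c(O)cc(O)cc4[C@@H]4c5c(cc(O)cc5[C@H]23)O[C@H]4c2ccc(O)cc2)cc1 | target

**Totals**
Total steps: 19. Longest linear sequence: 15 steps (1–7, 9, 13–19).

**Steps most likely to fail**

Step 13 (annulation). The aryl anion may be protonated by the solvent or diverted into 4-exo attack on the ester before it reaches the ketone, the hindered tertiary carbanion may be arylated on oxygen or nitrogen instead of carbon, and the benzylic centre of 15 may epimerize. The fallback sets out from 15 and makes the two bonds one after the other by known reactions. The sodium salt of 15 (NaH, DMF) is C-arylated with (3,5-dimethoxyphenyl)(2,4,6-trimethylphenyl)iodonium tetrafluoroborate F1 (prepared from 3,5-dimethoxyphenylboronic acid and (diacetoxyiodo)mesitylene with BF3·OEt2), a metal-free α-arylation in which the unhindered aryl group is transferred, to give prop-2-en-1-yl (3S)-2-cyano-3-(DHB-4-yl)-2-(3,5-dimethoxyphenyl)-4-(4-methoxyphenyl)-4-oxobutanoate F2. Both ring positions ortho to the new bond are equivalent and activated by the methoxy groups, so CF3CO2H and Et3SiH at low temperature should close the five-membered ring by Friedel–Crafts hydroxyalkylation at the ketone and reduce the resulting cation in the same flask, giving prop-2-en-1-yl (2S,3R)-1-cyano-2-(DHB-4-yl)-4,6-dimethoxy-3-(4-methoxyphenyl)-2,3-dihydro-1H-indene-1-carboxylate F3. Deallylation, decarboxylation and base equilibration of F3 under the conditions of step 14 come back to the route at 28.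

Step 18 (eight-membered ring). The medium-ring closure may be slow enough for elimination to the benzylidene indane, intermolecular alkylation or acid opening of the dihydrobenzofuran to take over, and the cation may be attacked from the wrong face at C7b. The fallback sets out from 29 and closes the ring by an irreversible acylation. Pinnick oxidation (NaClO2, NaH2PO4, 2-methylbut-2-ene) gives (1S,2R,3R)-2-(DHB-4-yl)-4,6-dimethoxy-3-(4-methoxyphenyl)-2,3-dihydro-1H-indene-1-carboxylic acid F4. Intramolecular Friedel–Crafts acylation through the mixed trifluoroacetic anhydride (or the acid chloride with SnCl4) at the same arene carbon gives the eight-membered diaryl ketone F5 (the 7b-oxo compound lacking the 7b aryl group). Addition of 30 in the presence of CeCl3 gives the tertiary carbinol F6, and ionic hydrogenation (Et3SiH, CF3CO2H) of the ring-bound cation comes back to the route at 32.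

Step 9 (conjugate addition). Transmetalation and insertion of the ortho-substituted boronic acid may be slow, so that protodeboronation, base-induced retro-Knoevenagel cleavage of 14 or weak catalyst control of the new centre compete. The fallback sets out from 10 and gives up catalyst control. Magnesium insertion (Mg, LiCl, THF) gives (DHB-4-yl)magnesium bromide F7, which adds to 14 under CuBr·SMe2 catalysis at −78 °C. Because the dihydrobenzofuran is already a single enantiomer, the product is 15 together with its (3S)-epimer F8, which are diastereomers and are separated by chromatography; the route is rejoined at 15.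

**Further compounds**
F1 | step 13 | (3,5-dimethoxyphenyl)(2,4,6-trimethylphenyl)iodonium tetrafluoroborate | COc1cc(OC)cc(c1)[I+]c1c(C)cc(C)cc1C.F[B-](F)(F)F
F2 | step 13 | prop-2-en-1-yl (3S)-2-cyano-3-(DHB-4-yl)-2-(3,5-dimethoxyphenyl)-4-(4-methoxyphenyl)-4-oxobutanoate (both C2 epimers) | C=CCOC(=O)C(C#N)(c1cc(OC)cc(OC)c1)[C@@H](C(=O)c1ccc(OC)cc1)c1cc(OC)cc2O[C@@H](c3ccc(OC)cc3)[C@H](c3cc(OC)cc(OC)c3)c12
F3 | step 13 | prop-2-en-1-yl (2S,3R)-1-cyano-2-(DHB-4-yl)-4,6-dimethoxy-3-(4-methoxyphenyl)-2,3-dihydro-1H-indene-1-carboxylate (both C1 epimers) | C=CCOC(=O)C1(C#N)c2cc(OC)cc(OC)c2[C@@H](c2ccc(OC)cc2)[C@H]1c1cc(OC)cc2O[C@@H](c3ccc(OC)cc3)[C@H](c3cc(OC)cc(OC)c3)c12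
F4 | step 18 | (1S,2R,3R)-2-(DHB-4-yl)-4,6-dimethoxy-3-(4-methoxyphenyl)-2,3-dihydro-1H-indene-1-carboxylic acid | OC(=O)[C@@H]1c2cc(OC)cc(OC)c2[C@@H](c2ccc(OC)cc2)[C@H]1c1cc(OC)cc2O[C@@H](c3ccc(OC)cc3)[C@H](c3cc(OC)cc(OC)c3)c12
F5 | step 18 | eight-membered ring ketone (32 with C=O at C7b in place of CH(4-methoxyphenyl)) | COc1ccc([C@@H]2c3c(OC)cc(OC)cc3[C@H]3C(=O)c4c(OC)cc(OC)cc4[C@@H]4c5c(cc(OC)cc5[C@H]23)O[C@H]4c2ccc(OC)cc2)cc1
F6 | step 18 | 7b-hydroxy derivative of 32 (tertiary carbinol, both C7b epimers) | COc1ccc([C@@H]2c3c(OC)cc(OC)cc3[C@H]3C(O)(c4ccc(OC)cc4)c4c(OC)cc(OC)cc4[C@@H]4c5c(cc(OC)cc5[C@H]23)O[C@H]4c2ccc(OC)cc2)cc1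
F7 | step 9 | (DHB-4-yl)magnesium bromide | COc1ccc(cc1)[C@@H]2Oc3cc(OC)cc([Mg]Br)c3[C@H]2c4cc(OC)cc(OC)c4
F8 | step 9 | prop-2-en-1-yl (3S)-2-cyano-3-(DHB-4-yl)-4-(4-methoxyphenyl)-4-oxobutanoate (both C2 epimers) | C=CCOC(=O)C(C#N)[C@H](C(=O)c1ccc(OC)cc1)c1cc(OC)cc2O[C@@H](c3ccc(OC)cc3)[C@H](c3cc(OC)cc(OC)c3)c12
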